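**Retrosynthetic overview**

1. Target 12 ⇒ bis[(E)-2-hydroxycinnamate] 11: both pyranone rings are opened at the lactone C(acyl)–O bonds and are closed together in the last step.
2. 11 ⇒ mono-silyl ether 10 ⇒ 9 + 3: the (E)-styryl C–C bond comes from Heck arylation of a vinyl group on the quaternary carbon.
3. 9 ⇒ 8 ⇒ 6 + 7: vinyl from formyl; the cyclohexene and both stereocentres come from an exo- and enantioselective Diels–Alder reaction of aryl diene 6 with methacrolein.
4. 6 ⇒ 5 ⇒ 3 + 4, and 3 ⇒ 1 + 2: silyl ether, Suzuki coupling, Wittig olefination.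
5. Ring order: benzene rings are bought; cyclohexene in step 4; both pyranone rings last, in step 7.

Assumption: 1, 2, 4 and 7 are bought (4 is otherwise one step from 2-methylbut-1-en-3-yne and pinacolborane); in names the cyclohexene carbon bearing the aryl group is C1 and the quaternary carbon is C6.

**Route**

Step 1
Reactants: 1 5-bromo-2-hydroxy-4-methoxybenzaldehyde; 2 methyl (triphenylphosphoranylidene)acetate
Product: 3 methyl (E)-3-(5-bromo-2-hydroxy-4-methoxyphenyl)prop-2-enoate
Conditions: toluene, 23 °C, 12 h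
Reagents that add atoms: none
Why: Wittig olefination with a stabilized ylide gives the (E)-cinnamate, whose geometry keeps the phenol from lactonizing, so the open hydroxy ester is carried on as the masked pyranone.

Step 2
Reactants: 3 methyl (E)-3-(5-bromo-2-hydroxy-4-methoxyphenyl)prop-2-enoate; 4 4,4,5,5-tetramethyl-2-[(1E)-3-methylbuta-1,3-dien-1-yl]-1,3,2-dioxaborolane
Product: 5 methyl (E)-3-{2-hydroxy-4-methoxy-5-[(1E)-3-methylbuta-1,3-dien-1-yl]phenyl}prop-2-enoate
Conditions: Pd(OAc)2 (3 mol%), SPhos (2-dicyclohexylphosphino-2',6'-dimethoxybiphenyl, 6 mol%), K3PO4, dioxane/H2O 10:1, 70 °C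
Reagents that add atoms: none
Why: Suzuki–Miyaura coupling transfers the (E)-dienyl group with retention of geometry, and the electron-rich biaryl phosphine copes with the electron-rich, ortho-substituted bromide and the free phenol.

Step 3
Reactants: 5 methyl (E)-3-{2-hydroxy-4-methoxy-5-[(1E)-3-methylbuta-1,3-dien-1-yl]phenyl}prop-2-enoate
Product: 6 methyl (E)-3-{2-[(tert-butyldimethylsilyl)oxy]-4-methoxy-5-[(1E)-3-methylbuta-1,3-dien-1-yl]phenyl}prop-2-enoate
Conditions: TBSCl, imidazole, DMF, 23 °C
Reagents that add atoms: tert-butyldimethylsilyl chloride (TBSCl), CC(C)(C)[Si](C)(C)Cl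
Why: Silyl ether formation masks the acidic phenol so that it cannot quench the cationic boron Lewis acid of step 4.

Step 4
Reactants: 6 methyl (E)-3-{2-[(tert-butyldimethylsilyl)oxy]-4-methoxy-5-[(1E)-3-methylbuta-1,3-dien-1-yl]phenyl}prop-2-enoate; 7 methacrolein
Product: 8 methyl (E)-3-{2-[(tert-butyldimethylsilyl)oxy]-5-[(1R,6S)-6-formyl-3,6-dimethylcyclohex-2-en-1-yl]-4-methoxyphenyl}prop-2-enoate
Conditions: (S)-1-(2,4,6-trimethylphenyl)-3,3-bis(3,5-dimethylphenyl)tetrahydro-1H,3H-pyrrolo[1,2-c][1,3,2]oxazaborole (20 mol%), (CF3SO2)2NH (18 mol%), CH2Cl2, −78 °C, dienophile in threefold excess; then Et3N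
Reagents that add atoms: none
Why: Proposed new method: exo- and enantioselective Diels–Alder addition of an α-substituted acrolein to an open-chain (E)-1-aryl diene under a chiral oxazaborolidinium ion whose boron carries a 2,6-disubstituted aryl "roof": methacrolein binds boron in the s-trans form with the formyl C–H···O contact and stacks on the near 3,5-dimethylphenyl group so that only its C2 re face is open (6S quaternary centre), the ortho-methyl groups of the mesityl ring cover the B–O=C region where the diene backbone would lie in the endo mode, and the remaining exo mode (small methyl under the diene, complexed formyl pointing outward) puts formyl trans and methyl cis to the aryl group (1R), with regiochemistry fixed by the concordant 1-aryl ("ortho") and 3-methyl ("para") effects; the closest known reaction types are the oxazaborolidinium-catalysed enantioselective Diels–Alder reactions of methacrolein (exo with cyclopentadiene, not shown as exo-selective with open-chain 1-substituted dienes) and exo-selective Diels–Alder reactions under aluminium tris(2,6-diphenylphenoxide), Al(OC6H3Ph2)3.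

Step 5
Reactants: 8 methyl (E)-3-{2-[(tert-butyldimethylsilyl)oxy]-5-[(1R,6S)-6-formyl-3,6-dimethylcyclohex-2-en-1-yl]-4-methoxyphenyl}prop-2-enoate
Product: 9 methyl (E)-3-{2-[(tert-butyldimethylsilyl)oxy]-5-[(1S,6R)-6-ethenyl-3,6-dimethylcyclohex-2-en-1-yl]-4-methoxyphenyl}prop-2-enoate
Conditions: Ph3PCH3Br, KN(SiMe3)2, THF, −78 → 0 °C
Reagents that add atoms: methyltriphenylphosphonium bromide, C[P+](c1ccccc1)(c1ccccc1)c1ccccc1.[Br-]
Why: Wittig methylenation of the non-enolizable neopentyl aldehyde (no α-hydrogen, so the quaternary centre cannot epimerize) is much faster at 0 °C than any reaction of the ylide with the conjugated ester; the descriptors change only because the substituent priorities change.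

Step 6
Reactants: 9 methyl (E)-3-{2-[(tert-butyldimethylsilyl)oxy]-5-[(1S,6R)-6-ethenyl-3,6-dimethylcyclohex-2-en-1-yl]-4-methoxyphenyl}prop-2-enoate; 3 methyl (E)-3-(5-bromo-2-hydroxy-4-methoxyphenyl)prop-2-enoate
Product: 10 methyl (E)-3-{2-[(tert-butyldimethylsilyl)oxy]-5-[(1S,6R)-6-{(E)-2-[4-hydroxy-2-methoxy-5-((E)-3-methoxy-3-oxoprop-1-en-1-yl)phenyl]ethenyl}-3,6-dimethylcyclohex-2-en-1-yl]-4-methoxyphenyl}prop-2-enoate
Conditions: Pd2(dba)3 (2.5 mol%), [HP(t-Bu)3]BF4 (10 mol%), Cy2NMe, dioxane, 70 °C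
Reagents that add atoms: none
Why: Mizoroki–Heck arylation: aryl–palladium adds to the unhindered CH2 terminus of the vinyl group and, since the quaternary carbon offers no β-hydrogen, β-hydride elimination can only give the conjugated (E)-styrene, while the 1,2-disubstituted cinnamate and trisubstituted ring alkenes are far slower acceptors.

Step 7
Reactants: 10 methyl (E)-3-{2-[(tert-butyldimethylsilyl)oxy]-5-[(1S,6R)-6-{(E)-2-[4-hydroxy-2-methoxy-5-((E)-3-methoxy-3-oxoprop-1-en-1-yl)phenyl]ethenyl}-3,6-dimethylcyclohex-2-en-1-yl]-4-methoxyphenyl}prop-2-enoate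
Product: 12 6-[(1S,6R)-3,6-dimethyl-6-[(E)-2-(7-methoxy-2-oxo-2H-chromen-6-yl)ethenyl]cyclohex-2-en-1-yl]-7-methoxy-2H-chromen-2-one, via free bis-phenol diester 11 (not isolated)
Conditions: KHF2 (1.1 equiv), MeOH, 23 °C, 1 h; then n-Bu3P (40 mol%), 65 °C
Reagents that add atoms: none
Why: Fluoride cleaves the aryl silyl ether and nucleophilic phosphine catalysis then closes both lactones (n-Bu3P adds to the β-carbon of each (E)-2-hydroxycinnamate, the saturated β-phosphonio ester rotates, the ortho-phenol attacks the ester carbonyl to form the two ring C–O bonds, and E1cB loss of the phosphine restores C3=C4) under neutral conditions that leave the styryl and ring alkenes and both stereocentres untouched.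

**Compound list**

1 | 5-bromo-2-hydroxy-4-methoxybenzaldehyde | O=Cc1cc(Br)c(OC)cc1O | starting material
2 | methyl (triphenylphosphoranylidene)acetate | COC(=O)C=P(c1ccccc1)(c1ccccc1)c1ccccc1 | starting material
3 | methyl (E)-3-(5-bromo-2-hydroxy-4-methoxyphenyl)prop-2-enoate | COC(=O)/C=C/c1cc(Br)c(OC)cc1O | intermediate
4 | 4,4,5,5-tetramethyl-2-[(1E)-3-methylbuta-1,3-dien-1-yl]-1,3,2-dioxaborolane | CC(=C)/C=C/B1OC(C)(C)C(C)(C)O1 | starting material
5 | methyl (E)-3-{2-hydroxy-4-methoxy-5-[(1E)-3-methylbuta-1,3-dien-1-yl]phenyl}prop-2-enoate | COC(=O)/C=C/c1cc(/C=C/C(C)=C)c(OC)cc1O | intermediate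
6 | methyl (E)-3-{2-[(tert-butyldimethylsilyl)oxy]-4-methoxy-5-[(1E)-3-methylbuta-1,3-dien-1-yl]phenyl}prop-2-enoate | COC(=O)/C=C/c1cc(/C=C/C(C)=C)c(OC)cc1O[Si](C)(C)C(C)(C)C | intermediate
7 | methacrolein (2-methylprop-2-enal) | CC(=C)C=O | starting material
8 | methyl (E)-3-{2-[(tert-butyldimethylsilyl)oxy]-5-[(1R,6S)-6-formyl-3,6-dimethylcyclohex-2-en-1-yl]-4-methoxyphenyl}prop-2-enoate | O=C[C@@]1(C)CCC(C)=C[C@@H]1c1cc(/C=C/C(=O)OC)c(O[Si](C)(C)C(C)(C)C)cc1OC | intermediate
9 | methyl (E)-3-{2-[(tert-butyldimethylsilyl)oxy]-5-[(1S,6R)-6-ethenyl-3,6-dimethylcyclohex-2-en-1-yl]-4-methoxyphenyl}prop-2-enoate | C=C[C@@]1(C)CCC(C)=C[C@@H]1c1cc(/C=C/C(=O)OC)c(O[Si](C)(C)C(C)(C)C)cc1OC | intermediate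
10 | methyl (E)-3-{2-[(tert-butyldimethylsilyl)oxy]-5-[(1S,6R)-6-{(E)-2-[4-hydroxy-2-methoxy-5-((E)-3-methoxy-3-oxoprop-1-en-1-yl)phenyl]ethenyl}-3,6-dimethylcyclohex-2-en-1-yl]-4-methoxyphenyl}prop-2-enoate | COC(=O)/C=C/c1cc(/C=C/[C@@]2(C)CCC(C)=C[C@@H]2c2cc(/C=C/C(=O)OC)c(O[Si](C)(C)C(C)(C)C)cc2OC)c(OC)cc1O | intermediate
11 | methyl (E)-3-{2-hydroxy-5-[(1S,6R)-6-{(E)-2-[4-hydroxy-2-methoxy-5-((E)-3-methoxy-3-oxoprop-1-en-1-yl)phenyl]ethenyl}-3,6-dimethylcyclohex-2-en-1-yl]-4-methoxyphenyl}prop-2-enoate (not isolated) | COC(=O)/C=C/c1cc(/C=C/[C@@]2(C)CCC(C)=C[C@@H]2c2cc(/C=C/C(=O)OC)c(O)cc2OC)c(OC)cc1O | intermediate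
12 | 6-[(1S,6R)-3,6-dimethyl-6-[(E)-2-(7-methoxy-2-oxo-2H-chromen-6-yl)ethenyl]cyclohex-2-en-1-yl]-7-methoxy-2H-chromen-2-one | COc1cc2oc(=O)ccc2cc1/C=C/[C@@]1(C)CCC(C)=C[C@@H]1c1cc2ccc(=O)oc2cc1OC | target

**Step count and risks**

Total steps: 7. Longest linear sequence: 7 steps (1 → 3 → 5 → 6 → 8 → 9 → 10 → 12); compound 3 is used a second time in step 6.

The three steps most likely to fail:

Step 4 (the proposed new step). Lewis-acid-bound methacrolein normally prefers the endo mode with open-chain dienes, so the exo control by the roofed catalyst may be incomplete. The hindered boron may bind the aldehyde poorly, and the electron-rich diene may oligomerize. If only the sense of induction is wrong, the antipodal catalyst corrects it. The fallback uses known chemistry and sets out from 6. Thermal Diels–Alder dimerization of 6 (toluene, 110 °C, 2,6-di-tert-butyl-4-methylphenol as radical inhibitor) uses the isopropenyl end of a second molecule as the dienophile. After chromatographic removal of the cis isomer and regioisomers it gives the racemic trans-dimer, dimethyl bis-silyl ether F1. Preparative HPLC on a chiral stationary phase gives the (1S,6R)-bis-silyl ether F2. The conditions of step 7 with 2.2 equiv KHF2 remove both silyl groups and give 11, where the route is rejoined; steps 5 and 6 are then not needed.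

Step 6. The vinyl group sits on a quaternary carbon next to a bulky aryl group, and the bromide 3 is electron-rich, so the Heck coupling may be slow; the temperature should stay at or below about 80 °C to protect the 1,5-diene core. The fallback sets out from 8, so it also covers a poor methylenation in step 5. Takai olefination (CrCl2, CHI3, THF, 0 °C) gives the (E)-vinyl iodide F3. Miyaura borylation of 3 (B2pin2, Pd(dppf)Cl2, KOAc, dioxane, 80 °C) gives the aryl pinacol boronate F4. Suzuki–Miyaura coupling of the two (Pd(dppf)Cl2, K3PO4, dioxane/H2O, 50 °C) gives 10, where the route is rejoined.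

Step 7. Phosphine addition to the electron-rich cinnamates may be slow, and the second ring closure may lag behind the first. The fallback sets out from 11 and replaces nucleophilic catalysis by triplet energy transfer. (−)-Riboflavin (C17H20N4O6, 5 mol%), 402 nm light, MeCN/MeOH, argon, 23 °C isomerizes the polarized cinnamate double bonds from E to Z in preference to the higher-energy styryl bond. The Z-hydroxy esters lactonize as they form, which gives 12 directly; this fallback makes no new compound (F0).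

**Further compounds**

F1 | step 4 | racemic trans-dimer of 6: methyl (E)-3-{2-[(tert-butyldimethylsilyl)oxy]-5-[(1S*,6R*)-6-{(E)-2-[4-[(tert-butyldimethylsilyl)oxy]-2-methoxy-5-((E)-3-methoxy-3-oxoprop-1-en-1-yl)phenyl]ethenyl}-3,6-dimethylcyclohex-2-en-1-yl]-4-methoxyphenyl}prop-2-enoate (racemate) | COC(=O)/C=C/c1cc(/C=C/C2(C)CCC(C)=CC2c2cc(/C=C/C(=O)OC)c(O[Si](C)(C)C(C)(C)C)cc2OC)c(OC)cc1O[Si](C)(C)C(C)(C)C
F2 | step 4 | (1S,6R)-enantiomer of F1 (bis-silyl ether of 11) | COC(=O)/C=C/c1cc(/C=C/[C@@]2(C)CCC(C)=C[C@@H]2c2cc(/C=C/C(=O)OC)c(O[Si](C)(C)C(C)(C)C)cc2OC)c(OC)cc1O[Si](C)(C)C(C)(C)C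
F3 | step 6 | methyl (E)-3-{2-[(tert-butyldimethylsilyl)oxy]-5-[(1S,6S)-6-[(E)-2-iodoethenyl]-3,6-dimethylcyclohex-2-en-1-yl]-4-methoxyphenyl}prop-2-enoate | I/C=C/[C@@]1(C)CCC(C)=C[C@@H]1c1cc(/C=C/C(=O)OC)c(O[Si](C)(C)C(C)(C)C)cc1OC
F4 | step 6 | methyl (E)-3-[2-hydroxy-4-methoxy-5-(4,4,5,5-tetramethyl-1,3,2-dioxaborolan-2-yl)phenyl]prop-2-enoate | COC(=O)/C=C/c1cc(B2OC(C)(C)C(C)(C)O2)c(OC)cc1O
F0 | step 7 | none | none
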